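The earlier runs and the new flask are calculated with made-up constants.

You cannot tell from the substrate percentages which of these two runs had the larger charge: Monday's run at 0.70 M and Sunday's at 1.1 M, charges a factor of 1.57 apart, have 37.5 % and 38.8 % of their substrate left at 2.50 h, a gap of 1.3 percentage points against a scatter of 1 point on each reading.

| flask | substrate | remark | time |
|---|---|---|---|
| Monday's | 0.70 M | run made earlier |  |
| Sunday's | 1.1 M | run made earlier |  |
| flask | 0.50 M |  | 2.5 h |

| run | time / h | intermediate C / % | intermediate B / % | intermediate A / % | intermediate D / % | product / % | substrate / % |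
|---|---|---|---|---|---|---|---|
| Monday's | 0.200 | 0 | 3.3 | 4.8 | 0 | 0 | 93.2 |
| Monday's | 0.417 | 2.5 | 4.3 | 10.2 | 0 | 1.3 | 85.0 |
| Monday's | 0.667 | 1.7 | 6.7 | 13.1 | 0 | 0.7 | 76.0 |
| Monday's | 1.33 | 4.5 | 10.7 | 20.1 | 0.8 | 3.8 | 62.0 |
| Monday's | 2.50 | 9.5 | 10.9 | 28.9 | 0 | 5.9 | 37.5 |
| Sunday's | 0.200 | 1.2 | 1.4 | 4.8 | 0 | 0 | 93.2 |
| Sunday's | 0.417 | 1.4 | 5.7 | 8.4 | 0 | 3.4 | 86.4 |
| Sunday's | 0.667 | 1.3 | 10.6 | 13.4 | 0.1 | 0 | 78.1 |
| Sunday's | 1.33 | 5.3 | 10.8 | 20.7 | 0 | 3.0 | 61.1 |
| Sunday's | 2.50 | 10.8 | 14.3 | 29.5 | 2.1 | 8.7 | 38.8 |

(readings scatter by 1 percentage point)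



* the species in which most of what was charged as substrate, at 2.5 h sits (intermediate A / intermediate B / intermediate C / product / intermediate D / substrate)
* the largest share itself, whichever of these holds it, in percent of the substrate charged

Write the balance of the substrate as f, the fraction of the charge still there, and let the loss go in proportion to f, the first-order form these two runs suggest:

df/dt = −k f, so f = exp(−k t)

The charge is absent from this balance, so under it Sunday's larger charge ends where Monday's ends. Take −ln f / t from the geometric mean of the two end readings as the loss constant, the observed first-order rate constant, which is the share of the remaining substrate lost per hour: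

k = 0.386 /h

The flask at 0.50 M stands a factor of 1.40 below Monday's charge, a smaller step than the one between the two runs, so my own reckoning carries k over unchanged:

f at 2.5 h = 38.1 %

That stands above the readings of intermediate A, 28.9 % and 29.5 %. The forecast, a little above my figure, names substrate at 38.5 %: “Substrate decay therefore looks first order, with no visible concentration dependence”.

The flask gives substrate at 38.3 %, which is 0.20 points above the figure from the loss constant.

    substrate → intermediate A (k = 0.00410 /min)
    substrate → intermediate B (k = 0.00230 /min)
    intermediate A ⇌ intermediate C (K = 0.490, k = 0.00830 /min)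
    intermediate C ⇌ intermediate D (K = 2.80, k = 7.90 × 10⁻⁴ /min)
    intermediate B → product (k = 0.00600 /min)
    intermediate D ⇌ product (K = 2.70, k = 0.00110 /min)

Held at this time, the substrate left in the flask stays within 5 points of its value for charges from at least 0.062 M to 4.0 M, whereas at this charge it has moved that far by 2.18 h and by 2.86 h. Put the loss constant of 0.386 /h to the same flask left until 6.0 h and you reckon 9.87 % of the substrate remaining; that flask holds 9.99 %, and the largest share of its charge now sits in intermediate A, at 37.9 %.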